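Ring B carries oxygen on B1 (ether to ring A), B3, B5 and B6 (ether to ring C), with B3 and B6 para. This pattern is the imprint of a Dötz benzannulation, so ring B is disconnected at B2–B3, B1–B6 and B5–B6. In one operation a methoxy(β-methoxyvinyl)carbene of Cr(CO)5 (B3–B4–B5), the ethynyl ether of 2,4,6-trimethoxyphenol (B1–B2, ring A attached) and one CO ligand (B6) close ring B and deliver the ring A–B unit with only the B6 hydroxyl free. That phenol is then joined to ring C by copper-catalysed etherification, ring D is added by Suzuki coupling, and BBr3 frees all ten hydroxyls.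

Key step: step 5

Remark on the chemistry: all ten hydroxyls travel as methyl ethers, with methoxy at both the carbene carbon and the vinyl terminus, so that methoxide-catalysed methanol addition cannot scramble alkoxy groups and one reagent unmasks every oxygen; 2,4,6-trimethoxyphenol is taken as a catalogue compound.

Step 1
Reactants: 1 chromium hexacarbonyl Cr(CO)6; 2 ethynyltrimethylsilane
Product: 5 pentacarbonyl[1-methoxy-3-(trimethylsilyl)prop-2-yn-1-ylidene]chromium, via LiC≡CSiMe3 3 (not isolated), via acylchromate (CO)5Cr=C(OLi)C≡CSiMe3 4 (not isolated)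
Conditions: n-BuLi, THF, −78 °C; then Cr(CO)6, −78 to 0 °C; then MeOTf, CH2Cl2, 0 °C to rt
Reagents that add atoms: methyl trifluoromethanesulfonate (MeOTf), COS(=O)(=O)C(F)(F)F
Why: Fischer carbene synthesis, in which the lithium acetylide adds to a CO ligand to give the acylchromate and the hard electrophile MeOTf methylates its oxygen.

Step 2
Reactants: 5 pentacarbonyl[1-methoxy-3-(trimethylsilyl)prop-2-yn-1-ylidene]chromium
Product: 7 pentacarbonyl[(E)-1,3-dimethoxyprop-2-en-1-ylidene]chromium, via ethynylcarbene complex (CO)5Cr=C(OMe)C≡CH 6 (not isolated)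
Conditions: NaOMe (0.2 equiv), MeOH/THF, −20 °C to rt
Reagents that add atoms: methanol, CO
Why: Methoxide cleaves the activated C(sp)–Si bond and methanol adds to the strongly electrophilic alkynyl carbene in an alkoxide-catalysed Michael addition, a known reaction of alkynyl(alkoxy)carbene complexes; the push–pull product should settle as the E isomer, and exchange at the carbene carbon is degenerate because both alkoxy groups are methoxy.

Step 3
Reactants: 8 2,4,6-trimethoxyphenol; 9 trichloroethylene
Product: 11 2-{[(E)-1,2-dichloroethenyl]oxy}-1,3,5-trimethoxybenzene, via dichloroacetylene 10 (not isolated)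
Conditions: K2CO3, DMF, 70 °C
Reagents that add atoms: none
Why: Base-mediated elimination of HCl from trichloroethylene gives dichloroacetylene in solution, and anti addition of the phenoxide across it (nucleophilic addition to a haloalkyne) gives the (E)-1,2-dichlorovinyl ether.

Step 4
Reactants: 11 2-{[(E)-1,2-dichloroethenyl]oxy}-1,3,5-trimethoxybenzene
Product: 14 2-(ethynyloxy)-1,3,5-trimethoxybenzene, via chloroethynyl ether ArOC≡CCl 12 (not isolated), via lithium acetylide ArOC≡CLi 13 (not isolated)
Conditions: n-BuLi (2.2 equiv), THF, −78 to −40 °C; then H2O, −78 °C; used at once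
Reagents that add atoms: none
Why: Vinylic deprotonation and loss of LiCl give the chloroalkyne, chlorine–lithium exchange with the second equivalent of n-BuLi gives the lithium acetylide, and cold protonation frees the terminal aryl ynol ether (β-elimination followed by halogen–metal exchange), while the two ortho methoxy groups block ring lithiation next to oxygen.

Step 5
Reactants: 7 pentacarbonyl[(E)-1,3-dimethoxyprop-2-en-1-ylidene]chromium; 14 2-(ethynyloxy)-1,3,5-trimethoxybenzene
Product: 16 2,4-dimethoxy-6-(2,4,6-trimethoxyphenoxy)phenol, via arene complex (η6-phenol)Cr(CO)3 15 (not isolated)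
Conditions: THF, 55 °C, Ar; then air, Et2O, rt
Reagents that add atoms: none
Why: Proposed new method: thermal loss of one CO from 7 opens a site for alkyne 14, whose nucleophilic terminal CH carbon bonds to the electrophilic carbene carbon (B2–B3) so that chromium moves to the aryloxy-bearing carbon, CO then inserts there (B1–B6) to give a chromium-bound dienylketene, and ring B closes by thermal 6π-electrocyclisation of that dienylketene (B5–B6, six-membered ring) followed by tautomerisation to the phenol, which stays bound as its Cr(CO)3 complex 15 until air removes the metal. The closest known reaction type is the Dötz benzannulation of alkenyl(alkoxy)carbene chromium complexes with terminal alkynes; the pairing of a β-alkoxyvinyl carbene with an aryl ynol ether is the untested part. No stereocentre is formed. The step needs regioselective insertion, with the aryloxy carbon next to the CO-derived carbon, which the terminal alkyne secures sterically and the ynol ether polarisation reinforces electronically; it also needs CO insertion to outrun five-membered ring formation, for which the weakly donating aryloxy group, THF as solvent and a moderate temperature are chosen. Air is used for demetallation because stronger oxidants would take the 4-methoxyphenol on to the quinone.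

Step 6
Reactants: 17 1-iodo-3,5-dimethoxybenzene
Product: 18 2-bromo-1-iodo-3,5-dimethoxybenzene
Conditions: NBS, MeCN, 0 °C to rt
Reagents that add atoms: N-bromosuccinimide (NBS), O=C1CCC(=O)N1Br
Why: Electrophilic aromatic bromination should go to the position para to one methoxy and ortho to the other, which is less shielded than the position between the two methoxy groups, as is usual for 5-substituted resorcinol dimethyl ethers.

Step 7
Reactants: 16 2,4-dimethoxy-6-(2,4,6-trimethoxyphenoxy)phenol; 18 2-bromo-1-iodo-3,5-dimethoxybenzene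
Product: 19 2-(2-bromo-3,5-dimethoxyphenoxy)-1,5-dimethoxy-3-(2,4,6-trimethoxyphenoxy)benzene
Conditions: CuI (10 mol %), picolinic acid (20 mol %), K3PO4, DMSO, 85 °C, Ar
Reagents that add atoms: none
Why: Ullmann-type copper-catalysed diaryl ether synthesis with picolinic acid as ligand, a system suited to ortho-substituted phenols, in which the C–I bond reacts well ahead of the C–Br bond that is kept for the next step.

Step 8
Reactants: 19 2-(2-bromo-3,5-dimethoxyphenoxy)-1,5-dimethoxy-3-(2,4,6-trimethoxyphenoxy)benzene; 20 (2,4,6-trimethoxyphenyl)boronic acid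
Product: 21 2-{[2',4,4',6,6'-pentamethoxy-(1,1'-biphenyl)-2-yl]oxy}-1,5-dimethoxy-3-(2,4,6-trimethoxyphenoxy)benzene (decamethyl ether of the target)
Conditions: Pd(OAc)2 (5 mol %), SPhos (10 mol %), K3PO4, toluene/H2O, 100 °C; boronic acid in excess
Reagents that add atoms: none
Why: Suzuki–Miyaura coupling in which the bulky, electron-rich biarylphosphine SPhos supports oxidative addition and reductive elimination at a tetra-ortho-substituted biaryl axis, while the excess of boronic acid offsets protodeboronation.

Step 9
Reactants: 21 decamethyl ether of the target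
Product: 22 target
Conditions: BBr3 (15 equiv), CH2Cl2, −78 °C to rt; then H2O, 0 °C, under Ar
Reagents that add atoms: none
Why: Lewis acid ether cleavage, in which BBr3 binds each methoxy oxygen and bromide removes the methyl group by SN2 attack, while the diaryl ether and biaryl bonds offer no sp3 carbon and stay intact; hydrolysis of the aryl borates frees the ten phenols.

Compound list
1 | chromium hexacarbonyl, Cr(CO)6 | O=C=[Cr](=C=O)(=C=O)(=C=O)(=C=O)=C=O | starting material
2 | ethynyltrimethylsilane | C#C[Si](C)(C)C | starting material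
3 | lithium (trimethylsilyl)acetylide | [Li]C#C[Si](C)(C)C | intermediate
4 | lithium pentacarbonyl[1-oxido-3-(trimethylsilyl)prop-2-yn-1-ylidene]chromate (acylchromate) | [Li+].[O-]C(C#C[Si](C)(C)C)=[Cr](=C=O)(=C=O)(=C=O)(=C=O)=C=O | intermediate
5 | pentacarbonyl[1-methoxy-3-(trimethylsilyl)prop-2-yn-1-ylidene]chromium | COC(C#C[Si](C)(C)C)=[Cr](=C=O)(=C=O)(=C=O)(=C=O)=C=O | intermediate
6 | pentacarbonyl(1-methoxyprop-2-yn-1-ylidene)chromium | COC(C#C)=[Cr](=C=O)(=C=O)(=C=O)(=C=O)=C=O | intermediate
7 | pentacarbonyl[(E)-1,3-dimethoxyprop-2-en-1-ylidene]chromium | COC(/C=C/OC)=[Cr](=C=O)(=C=O)(=C=O)(=C=O)=C=O | intermediate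
8 | 2,4,6-trimethoxyphenol | COc1cc(OC)c(O)c(OC)c1 | starting material
9 | trichloroethylene | ClC=C(Cl)Cl | starting material
10 | dichloroacetylene | ClC#CCl | intermediate
11 | 2-{[(E)-1,2-dichloroethenyl]oxy}-1,3,5-trimethoxybenzene | COc1cc(OC)c(O/C(Cl)=C\Cl)c(OC)c1 | intermediate
12 | 2-[(chloroethynyl)oxy]-1,3,5-trimethoxybenzene | COc1cc(OC)c(OC#CCl)c(OC)c1 | intermediate
13 | lithium (2,4,6-trimethoxyphenoxy)acetylide | COc1cc(OC)c(OC#C[Li])c(OC)c1 | intermediate
14 | 2-(ethynyloxy)-1,3,5-trimethoxybenzene | COc1cc(OC)c(OC#C)c(OC)c1 | intermediate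
15 | tricarbonyl[η6-2,4-dimethoxy-6-(2,4,6-trimethoxyphenoxy)phenol]chromium (η6 bond written as a dot) | COc1cc(OC)c(O)c(Oc2c(OC)cc(OC)cc2OC)c1.O=C=[Cr](=C=O)=C=O | intermediate
16 | 2,4-dimethoxy-6-(2,4,6-trimethoxyphenoxy)phenol | COc1cc(OC)c(O)c(Oc2c(OC)cc(OC)cc2OC)c1 | intermediate
17 | 1-iodo-3,5-dimethoxybenzene | COc1cc(I)cc(OC)c1 | starting material
18 | 2-bromo-1-iodo-3,5-dimethoxybenzene | COc1cc(OC)c(Br)c(I)c1 | intermediate
19 | 2-(2-bromo-3,5-dimethoxyphenoxy)-1,5-dimethoxy-3-(2,4,6-trimethoxyphenoxy)benzene | COc1cc(OC)c(Oc2cc(OC)cc(OC)c2Br)c(Oc2c(OC)cc(OC)cc2OC)c1 | intermediate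
20 | (2,4,6-trimethoxyphenyl)boronic acid | COc1cc(OC)c(B(O)O)c(OC)c1 | starting material
21 | 2-{[2',4,4',6,6'-pentamethoxy-(1,1'-biphenyl)-2-yl]oxy}-1,5-dimethoxy-3-(2,4,6-trimethoxyphenoxy)benzene | COc1cc(OC)c(Oc2cc(OC)cc(OC)c2-c2c(OC)cc(OC)cc2OC)c(Oc2c(OC)cc(OC)cc2OC)c1 | intermediate
22 | target | Oc1cc(O)c(Oc2cc(O)cc(O)c2Oc2cc(O)cc(O)c2-c2c(O)cc(O)cc2O)c(O)c1 | target

Total step count: 9. Longest linear sequence: 6 steps (steps 1, 2, 5, 7, 8, 9; the branch through steps 3 and 4 is equally long).

Steps most likely to fail

1. Step 5. The donor-stabilised carbene may lose CO too slowly, the vinylcarbene intermediate may cyclise without CO insertion to a five-membered ring, or the ynol ether may oligomerise before it is consumed. The fallback uses known chemistry, sets out from 8 and comes back at 16. Vilsmeier–Haack formylation (POCl3, DMF) of commercial 1-fluoro-3,5-dimethoxybenzene should give 2-fluoro-4,6-dimethoxybenzaldehyde F1. Nucleophilic aromatic substitution of its fluoride by the phenoxide of 8 (K2CO3, DMA, 130 °C) gives 2,4-dimethoxy-6-(2,4,6-trimethoxyphenoxy)benzaldehyde F2. Baeyer–Villiger oxidation with mCPBA in CH2Cl2 gives 2,4-dimethoxy-6-(2,4,6-trimethoxyphenoxy)phenyl formate F3, and methanolysis (K2CO3, MeOH) frees phenol 16.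

2. Step 8. Transmetalation at the doubly ortho-substituted palladium centre may be slower than protodeboronation of the electron-rich boronic acid, so that the bromide is left unchanged or is reduced. The fallback sets out from 19 and comes back at 21. Lithiation of commercial 1,3,5-trimethoxybenzene (n-BuLi, THF, 0 °C) gives (2,4,6-trimethoxyphenyl)lithium F5, and ZnCl2 converts it into chloro(2,4,6-trimethoxyphenyl)zinc F6. Negishi coupling of this reagent with 19 (Pd2(dba)3, RuPhos, THF/NMP, 70 °C) gives 21 without a boron reagent that can be protonated away.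

3. Step 7. C–O bond formation between two ortho-substituted, electron-rich partners may stall, the phenoxide may be oxidised in the presence of copper, or the bromide may couple a second time. The fallback sets out from 18 and 16 and comes back at 19. Oxidation of 18 with mCPBA and TsOH·H2O in MeCN, followed by 1,3,5-trimethoxybenzene, gives (2-bromo-3,5-dimethoxyphenyl)(2,4,6-trimethoxyphenyl)iodonium tosylate F4. The potassium phenoxide of 16 (t-BuOK, THF, rt) then takes over the bromodimethoxyphenyl group by ligand coupling at trivalent iodine, without a metal catalyst, to give 19.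

Further compounds
F1 | step 5 | 2-fluoro-4,6-dimethoxybenzaldehyde | COc1cc(F)c(C=O)c(OC)c1
F2 | step 5 | 2,4-dimethoxy-6-(2,4,6-trimethoxyphenoxy)benzaldehyde | COc1cc(OC)c(C=O)c(Oc2c(OC)cc(OC)cc2OC)c1
F3 | step 5 | 2,4-dimethoxy-6-(2,4,6-trimethoxyphenoxy)phenyl formate | COc1cc(OC)c(OC=O)c(Oc2c(OC)cc(OC)cc2OC)c1
F4 | step 7 | (2-bromo-3,5-dimethoxyphenyl)(2,4,6-trimethoxyphenyl)iodonium 4-methylbenzenesulfonate | COc1cc(OC)c(Br)c([I+]c2c(OC)cc(OC)cc2OC)c1.Cc1ccc(S([O-])(=O)=O)cc1
F5 | step 8 | (2,4,6-trimethoxyphenyl)lithium | [Li]c1c(OC)cc(OC)cc1OC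
F6 | step 8 | chloro(2,4,6-trimethoxyphenyl)zinc | COc1cc(OC)c([Zn]Cl)c(OC)c1
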